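**Retrosynthetic overview**
- The target comes from acetylation and C16–O ether closure of a 2,16,17-triol. The triol comes from hydride reduction of a macrocyclic α-ethoxycarbonyl butenolide.
- Key disconnection C1–C2: C1 acts as a β-acylvinyl anion (d3, an unsaturated homoenolate). It is released by two-electron reduction of the enol triflate of an acylmalonate and adds to the C2 enal carbon (a1). Carbocycle, lactone and C2 stereocentre form in this one step.
- Disconnection C13–C14: a C15 epoxy allylic chloride plus the γ-carbanion of doubly deprotonated diethyl acetylmalonate, which supplies C14, C1, C15, C16 and C17.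
- The epoxy chloride comes from (2E,6E)-farnesol by acetylation, terminal allylic oxidation, chlorination and reagent-controlled epoxidation of the only undeactivated alkene.
- Ring order: oxirane first, then the 14-membered carbocycle and the five-membered lactone together, then the lactone is recast as the 2,5-dihydrofuran.

**Assumptions**
- Cembrane numbering is used. C1 is the ring-fusion alkene carbon bearing C14, C2 is the OCH, and C15 is the alkene carbon bearing C16H2–O and C17H2–OAc. The target read from the SMILES is 2S,7S,8S,3E,11E.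
- The L-fructose-derived Shi ketone and both antipodes of the oxazoline–sulfonamide ligand L* are taken as purchasable. L* is N-[2-(4-isopropyl-4,5-dihydrooxazol-2-yl)-6-methylphenyl]methanesulfonamide, CC(C)C1COC(=N1)c1cccc(C)c1NS(C)(=O)=O. The SMILES omits its configuration. The ligand is defined as whichever antipode gives Re-face attack at C2.

**Route**

Step 1
Reactants: 1 (2E,6E)-farnesol
Product: 2 (2E,6E)-farnesyl acetate
Conditions: Ac2O, pyridine, DMAP (cat.), CH2Cl2, 0 °C → rt
Reagents that add atoms: acetic anhydride CC(=O)OC(C)=O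
Why: DMAP-catalysed acetylation (nucleophilic acyl substitution) masks the C2 alcohol and inductively deactivates C3=C4 toward the electrophilic oxidants of steps 2 and 4.

Step 2
Reactants: 2 (2E,6E)-farnesyl acetate
Product: 3 (2E,6E,10E)-12-hydroxyfarnesyl acetate
Conditions: SeO2 (0.2 equiv), t-BuOOH (3 equiv), salicylic acid (0.1 equiv), CH2Cl2, 0 °C → rt
Reagents that add atoms: tert-butyl hydroperoxide CC(C)(C)OO (oxygen atom, relayed through SeO2 O=[Se]=O)
Why: Catalytic Riley allylic oxidation (ene reaction, then [2,3]-sigmatropic shift) attacks the most electron-rich, terminal gem-dimethyl alkene and gives only the (E)-CH2OH group (future C13), with no stereocentre formed.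

Step 3
Reactants: 3 (2E,6E,10E)-12-hydroxyfarnesyl acetate
Product: 4 (2E,6E,10E)-12-chlorofarnesyl acetate
Conditions: NCS, Me2S, CH2Cl2, −30 → 0 °C
Reagents that add atoms: N-chlorosuccinimide O=C1CCC(=O)N1Cl
Why: In the Corey–Kim chlorination the alkoxysulfonium salt of the primary allylic alcohol collapses by SN2 attack of chloride without allylic transposition or E/Z loss, and the CH2Cl group then deactivates C11=C12 as the acetate does C3=C4.

Step 4
Reactants: 4 (2E,6E,10E)-12-chlorofarnesyl acetate
Product: 5 (2E,6S,7S,10E)-12-chloro-6,7-epoxy-3,7,11-trimethyldodeca-2,10-dien-1-yl acetate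
Conditions: L-fructose-derived Shi ketone (0.3 equiv), KHSO5 (as 2KHSO5·KHSO4·K2SO4, 1.4 equiv), K2CO3, Bu4NHSO4 (cat.), Na2B4O7/Na2EDTA buffer, MeCN–CH2(OMe)2–H2O, −5 → 0 °C
Reagents that add atoms: potassium peroxymonosulfate [K+].[O-]S(=O)(=O)OO
Why: In the Shi asymmetric epoxidation the electrophilic chiral dioxirane takes the only alkene without an allylic electron-withdrawing group (C7=C8), and the spiro transition state of the L-series ketone (mirror image of the D-ketone that gives R,R-epoxides) sets 7S,8S by syn-stereospecific oxygen transfer to the E-alkene.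

Step 5
Reactants: 5 (2E,6S,7S,10E)-12-chloro-6,7-epoxy-3,7,11-trimethyldodeca-2,10-dien-1-yl acetate; 6 diethyl acetylmalonate
Product: 8 diethyl 2-[(4E,8S,9S,12E)-8,9-epoxy-14-hydroxy-4,8,12-trimethyltetradeca-4,12-dienoyl]malonate, via acetate-protected acylmalonate 7 (not isolated)
Conditions: 6 (2.0 equiv), LiN(i-Pr)2 (4.1 equiv), THF, −78 → 0 °C; 5, Bu4NI (0.1 equiv), 0 °C → rt; then EtOH, rt, 2 h; AcOH quench
Reagents that add atoms: none
Why: In this Weiler/Harris-type γ-alkylation of a 1,3-dicarbonyl dianion the more basic terminal CH2 carbanion of doubly deprotonated 6 displaces the primary allylic chloride by SN2 (C13–C14 bond), the remaining tricarbonyl enolate is inert while LiOEt formed on adding EtOH transesterifies the acetate, and the trisubstituted epoxide is untouched.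

Step 6
Reactants: 8 diethyl 2-[(4E,8S,9S,12E)-8,9-epoxy-14-hydroxy-4,8,12-trimethyltetradeca-4,12-dienoyl]malonate
Product: 9 diethyl 2-[(4E,8S,9S,12E)-8,9-epoxy-4,8,12-trimethyl-14-oxotetradeca-4,12-dienoyl]malonate
Conditions: MnO2 (activated, 20 equiv), CH2Cl2, rt
Reagents that add atoms: none
Why: Chemoselective MnO2 oxidation converts the primary allylic alcohol into the (E)-enal and leaves the epoxide, the isolated alkene and the enolised tricarbonyl unoxidised.

Step 7
Reactants: 9 diethyl 2-[(4E,8S,9S,12E)-8,9-epoxy-4,8,12-trimethyl-14-oxotetradeca-4,12-dienoyl]malonate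
Product: 10 diethyl 2-[(4E,8S,9S,12E)-8,9-epoxy-4,8,12-trimethyl-14-oxo-1-(trifluoromethylsulfonyloxy)tetradeca-4,12-dienylidene]malonate
Conditions: Tf2O (1.15 equiv), i-Pr2NEt (1.5 equiv), CH2Cl2, −78 °C
Reagents that add atoms: triflic anhydride O=S(=O)(OS(=O)(=O)C(F)(F)F)C(F)(F)F
Why: In this enol triflate formation the amine deprotonates only the tricarbonyl CH, Tf2O traps the acyl oxygen at a temperature the epoxide and enal tolerate, and no E/Z isomers can arise because C15 carries two identical esters.

Step 8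
Reactants: 10 diethyl 2-[(4E,8S,9S,12E)-8,9-epoxy-4,8,12-trimethyl-14-oxo-1-(trifluoromethylsulfonyloxy)tetradeca-4,12-dienylidene]malonate
Product: 12 ethyl (2S,7S,8S,3E,11E)-2,16:7,8-diepoxy-16-oxocembra-1(15),3,11-trien-17-oate, via macrocyclic chromium alkoxide 11 (not isolated)
Conditions: CrCl2 (6 equiv), L* (6.6 equiv, enantiomer giving 2S), Et3N (6.6 equiv), NiCl2 (0.2 equiv), THF, rt; 10 added by syringe pump over 20 h (final 2 mM); aq. KNaC4H4O6
Reagents that add atoms: none
Why: Proposed new method: zerovalent nickel inserts into the electron-poor C1–OTf bond and transmetalation to trivalent chromium gives a β-chromio alkylidene malonate, so that C1 (otherwise an addition–elimination acceptor carbon) reacts as a β-acylvinyl anion and adds 1,2 to the equally electrophilic C2 enal carbon under high dilution, the sulfonamide ligand on chromium directs Re-face attack to set 2S, and alkoxide 11 closes onto whichever ester is cis to give the butenolide; the closest known reaction types are Nozaki–Hiyama–Kishi coupling of β-iodoacrylates with aldehydes, NHK macrocyclisation of alkenyl triflates and ligand-controlled asymmetric NHK alkenylation.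

Step 9
Reactants: 12 ethyl (2S,7S,8S,3E,11E)-2,16:7,8-diepoxy-16-oxocembra-1(15),3,11-trien-17-oate
Product: 13 (2S,7S,8S,3E,11E)-7,8-epoxycembra-1(15),3,11-triene-2,16,17-triol
Conditions: i-Bu2AlH (8 equiv), THF–toluene, −78 → −20 °C; aq. KNaC4H4O6
Reagents that add atoms: none
Why: i-Bu2AlH reduces the lactone and the conjugated ester in the 1,2 sense because the fully substituted β-carbon blocks conjugate hydride addition, the non-basic reagent leaves the acidic C2–H and hence 2S untouched, and the trisubstituted epoxide survives below −20 °C.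

Step 10
Reactants: 13 (2S,7S,8S,3E,11E)-7,8-epoxycembra-1(15),3,11-triene-2,16,17-triol
Product: 15 (2S,7S,8S,3E,11E)-17-acetoxy-2,16:7,8-diepoxycembra-1(15),3,11-triene, via hydroxymethyl dihydrofuran 14 (not isolated)
Conditions: PPh3, DIAD (1.3 equiv each), THF, 0 °C → rt; then Et3N, Ac2O, DMAP (cat.), rt
Reagents that add atoms: acetic anhydride CC(=O)OC(C)=O
Why: In the Mitsunobu cyclodehydration oxyphosphonium formation at the primary alcohols is reversible and only the CH2OH cis to C2 can be displaced (5-exo-tet) by the C2 hydroxyl, whose C–O bond is never broken so 2S is retained, and the one remaining primary alcohol is then acetylated in the same flask.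

**Compound list**
1 | (2E,6E)-farnesol | CC(C)=CCC/C(C)=C/CC/C(C)=C/CO | starting material
2 | (2E,6E)-farnesyl acetate | CC(C)=CCC/C(C)=C/CC/C(C)=C/COC(C)=O | intermediate
3 | (2E,6E,10E)-12-hydroxyfarnesyl acetate | OC/C(C)=C/CC/C(C)=C/CC/C(C)=C/COC(C)=O | intermediate
4 | (2E,6E,10E)-12-chlorofarnesyl acetate | ClC/C(C)=C/CC/C(C)=C/CC/C(C)=C/COC(C)=O | intermediate
5 | (2E,6S,7S,10E)-12-chloro-6,7-epoxy-3,7,11-trimethyldodeca-2,10-dien-1-yl acetate | ClC/C(C)=C/CC[C@]1(C)O[C@H]1CC/C(C)=C/COC(C)=O | intermediate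
6 | diethyl acetylmalonate | CC(=O)C(C(=O)OCC)C(=O)OCC | starting material
7 | acetate-protected acylmalonate: diethyl 2-[(4E,8S,9S,12E)-14-acetoxy-8,9-epoxy-4,8,12-trimethyltetradeca-4,12-dienoyl]malonate | CCOC(=O)C(C(=O)OCC)C(=O)CC/C(C)=C/CC[C@]1(C)O[C@H]1CC/C(C)=C/COC(C)=O | intermediate
8 | diethyl 2-[(4E,8S,9S,12E)-8,9-epoxy-14-hydroxy-4,8,12-trimethyltetradeca-4,12-dienoyl]malonate | CCOC(=O)C(C(=O)OCC)C(=O)CC/C(C)=C/CC[C@]1(C)O[C@H]1CC/C(C)=C/CO | intermediate
9 | diethyl 2-[(4E,8S,9S,12E)-8,9-epoxy-4,8,12-trimethyl-14-oxotetradeca-4,12-dienoyl]malonate | CCOC(=O)C(C(=O)OCC)C(=O)CC/C(C)=C/CC[C@]1(C)O[C@H]1CC/C(C)=C/C=O | intermediate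
10 | diethyl 2-[(4E,8S,9S,12E)-8,9-epoxy-4,8,12-trimethyl-14-oxo-1-(trifluoromethylsulfonyloxy)tetradeca-4,12-dienylidene]malonate | CCOC(=O)C(C(=O)OCC)=C(OS(=O)(=O)C(F)(F)F)CC/C(C)=C/CC[C@]1(C)O[C@H]1CC/C(C)=C/C=O | intermediate
11 | macrocyclic chromium alkoxide (drawn as the free 2S alcohol): diethyl 2-[(2S,7S,8S,3E,11E)-7,8-epoxy-2-hydroxy-4,8,12-trimethylcyclotetradeca-3,11-dien-1-ylidene]malonate | CCOC(=O)C(C(=O)OCC)=C1CC/C(C)=C/CC[C@]2(C)O[C@H]2CC/C(C)=C/[C@@H]1O | intermediate
12 | ethyl (2S,7S,8S,3E,11E)-2,16:7,8-diepoxy-16-oxocembra-1(15),3,11-trien-17-oate (α-ethoxycarbonyl butenolide fused at C1/C2 of the 14-membered ring) | CCOC(=O)C1=C2CC/C(C)=C/CC[C@]3(C)O[C@H]3CC/C(C)=C/[C@@H]2OC1=O | intermediate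
13 | (2S,7S,8S,3E,11E)-7,8-epoxycembra-1(15),3,11-triene-2,16,17-triol | OCC(CO)=C1CC/C(C)=C/CC[C@]2(C)O[C@H]2CC/C(C)=C/[C@@H]1O | intermediate
14 | hydroxymethyl dihydrofuran: (2S,7S,8S,3E,11E)-2,16:7,8-diepoxycembra-1(15),3,11-trien-17-ol | OCC1=C2CC/C(C)=C/CC[C@]3(C)O[C@H]3CC/C(C)=C/[C@@H]2OC1 | intermediate
15 | (2S,7S,8S,3E,11E)-17-acetoxy-2,16:7,8-diepoxycembra-1(15),3,11-triene (CNP0140293.1) | CC(=O)OCC1=C2CC/C(C)=C/CC[C@]3(C)O[C@H]3CC/C(C)=C/[C@@H]2OC1 | target

**Step count**
Total steps: 10. Longest linear sequence: 10 (1 → 15).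

**Steps most likely to fail**

Step 8 (macrocyclisation).
- The ester-flanked alkenylchromium may be too unreactive.
- It may be protonated or oligomerise.
- It may give a low C2 ratio.
- The C2–H of 12 is acidic, so 12 should be carried into step 9 without delay.

Fallback: the same C1–C2 bond is made with C1 as an acyl anion. Setting out from 5, alkylation with the lithium enolate of ethyl acetate (LiN(i-Pr)2, THF–DMPU, −78 °C) gives ethyl (4E,8S,9S,12E)-14-acetoxy-8,9-epoxy-4,8,12-trimethyltetradeca-4,12-dienoate F1. Reduction of both esters with i-Bu2AlH gives (2E,6S,7S,10E)-6,7-epoxy-3,7,11-trimethyltetradeca-2,10-diene-1,14-diol F2. NaHCO3-buffered Dess–Martin oxidation gives (2E,6S,7S,10E)-6,7-epoxy-3,7,11-trimethyltetradeca-2,10-dienedial F3. A chiral aminoindanol-derived triazolium carbene (i-Pr2NEt, toluene, high dilution) turns the saturated aldehyde into its Breslow intermediate, which adds to the enal carbonyl to give (2S,7S,8S,3E,11E)-7,8-epoxy-2-hydroxy-4,8,12-trimethylcyclotetradeca-3,11-dien-1-one F4. Its C2 epimer is a diastereomer and is removed by chromatography. Ethyl malonyl chloride and pyridine then give ethyl [(2S,7S,8S,3E,11E)-7,8-epoxy-4,8,12-trimethyl-1-oxocyclotetradeca-3,11-dien-2-yl] malonate F5. Its intramolecular Knoevenagel condensation (piperidinium acetate, cat.) comes back to the route at 12.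

Step 5 (dianion of the tricarbonyl compound).
- Double deprotonation of 6 may be incomplete.
- The dianion may be acylated by the acetate faster than it is alkylated.

Fallback: the tricarbonyl unit is assembled in two stages. Setting out from 5, the NaH/n-BuLi dianion of ethyl acetoacetate is alkylated at its γ-carbon to give ethyl (6E,10S,11S,14E)-16-acetoxy-10,11-epoxy-6,10,14-trimethyl-3-oxohexadeca-6,14-dienoate F6. C-acylation with ethyl chloroformate, mediated by MgCl2 and Et3N, adds the second ester and comes back to the route at 7. Ethanolysis as in step 5 then gives 8.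

Step 10 (selective cyclodehydration of a triol).
- Activation of the bis-allylic C2 alcohol would erode 2S.
- An oxyphosphonium stalled on the wrong CH2OH would lower the yield.

Fallback: both primary alcohols are activated at once, so no selection between them is needed. Setting out from 13, MsCl (2.2 equiv), 2,4,6-collidine and LiCl in DMF at 0 °C form both mesylates. The one cis to C2 is displaced internally by the C2 hydroxyl and the other by chloride, giving (2S,7S,8S,3E,11E)-17-chloro-2,16:7,8-diepoxycembra-1(15),3,11-triene F7. CsOAc in DMF then displaces the allylic chloride and comes back to the route at 15.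

Further compounds
F1 | step 8 | ethyl (4E,8S,9S,12E)-14-acetoxy-8,9-epoxy-4,8,12-trimethyltetradeca-4,12-dienoate | CCOC(=O)CC/C(C)=C/CC[C@]1(C)O[C@H]1CC/C(C)=C/COC(C)=O
F2 | step 8 | (2E,6S,7S,10E)-6,7-epoxy-3,7,11-trimethyltetradeca-2,10-diene-1,14-diol | OCCC/C(C)=C/CC[C@]1(C)O[C@H]1CC/C(C)=C/CO
F3 | step 8 | (2E,6S,7S,10E)-6,7-epoxy-3,7,11-trimethyltetradeca-2,10-dienedial | O=CCC/C(C)=C/CC[C@]1(C)O[C@H]1CC/C(C)=C/C=O
F4 | step 8 | (2S,7S,8S,3E,11E)-7,8-epoxy-2-hydroxy-4,8,12-trimethylcyclotetradeca-3,11-dien-1-one | O=C1CC/C(C)=C/CC[C@]2(C)O[C@H]2CC/C(C)=C/[C@@H]1O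
F5 | step 8 | ethyl [(2S,7S,8S,3E,11E)-7,8-epoxy-4,8,12-trimethyl-1-oxocyclotetradeca-3,11-dien-2-yl] malonate | O=C1CC/C(C)=C/CC[C@]2(C)O[C@H]2CC/C(C)=C/[C@@H]1OC(=O)CC(=O)OCC
F6 | step 5 | ethyl (6E,10S,11S,14E)-16-acetoxy-10,11-epoxy-6,10,14-trimethyl-3-oxohexadeca-6,14-dienoate | CCOC(=O)CC(=O)CC/C(C)=C/CC[C@]1(C)O[C@H]1CC/C(C)=C/COC(C)=O
F7 | step 10 | (2S,7S,8S,3E,11E)-17-chloro-2,16:7,8-diepoxycembra-1(15),3,11-triene | ClCC1=C2CC/C(C)=C/CC[C@]3(C)O[C@H]3CC/C(C)=C/[C@@H]2OC1
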